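**Retrosynthetic overview**
- Each E‑C(CH3)=CH–CH2 unit of the chain is traced back to a β‑keto ester (Z‑enol phosphate, then Me2CuLi, then DIBAL‑H). The C8–C9 and C4–C5 bonds come from alkylating the methyl acetoacetate dianion with the C15 and C20 allylic bromides.
- Key C–C bond (C10–C11): crossed Claisen condensation of the stereodefined ring ester with the lithium enolate of tert‑butyl acetate.
- Ring ester (1S,2S): OH‑directed hydrogenation of an alkylidene carbinol, made by SmI2 opening of an epoxy enoate, made by HWE on the epoxy aldehyde from Sharpless epoxidation of β‑cyclogeraniol.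
- Rings: the cyclohexane is present from the start (β‑cyclocitral). The only ring formed is the oxirane (step 2), opened again in step 5.

Assumption: carbon building blocks and metal enolates pre‑formed from them carry compound numbers; other reagents are named in the conditions; work‑up is aqueous NH4Cl unless stated.

**Step 1**
Reactants: 1 β‑cyclocitral (2,6,6‑trimethylcyclohex‑1‑ene‑1‑carbaldehyde)
Product: 2 β‑cyclogeraniol [(2,6,6‑trimethylcyclohex‑1‑en‑1‑yl)methanol]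
Conditions: NaBH4, MeOH, 0 °C
Reagents that add atoms: none
Why: Borohydride 1,2‑reduction of an enal whose tetrasubstituted β‑carbon resists conjugate attack; no stereocentre is formed.

**Step 2**
Reactants: 2 β‑cyclogeraniol
Product: 3 [(1S,6S)‑2,2,6‑trimethyl‑7‑oxabicyclo[4.1.0]heptan‑1‑yl]methanol
Conditions: Ti(OiPr)4 (10 mol%), L‑(+)‑diethyl tartrate (14 mol%), t‑BuOOH (2 equiv), 4 Å MS, CH2Cl2, −20 °C
Reagents that add atoms: tert‑butyl hydroperoxide, CC(C)(C)OO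
Why: Katsuki–Sharpless asymmetric epoxidation; L‑(+)‑DET attacks the same alkene face as in geraniol (which gives the 2S,3S epoxide), so the methyl‑bearing carbon becomes S and the cis‑fused oxirane fixes the second centre.

**Step 3**
Reactants: 3 epoxy alcohol
Product: 4 (1R,6S)‑2,2,6‑trimethyl‑7‑oxabicyclo[4.1.0]heptane‑1‑carbaldehyde
Conditions: TPAP (5 mol%), NMO (1.5 equiv), 4 Å MS, CH2Cl2, rt
Reagents that add atoms: none
Why: Ley–Griffith oxidation is neutral and spares the acid‑sensitive oxirane; the α‑carbon is quaternary so it cannot epimerise (the descriptor changes to R only through CIP priorities).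

**Step 4**
Reactants: 4 epoxy aldehyde; 5 triethyl phosphonoacetate
Product: 7 ethyl (2E)‑3‑[(1R,6S)‑2,2,6‑trimethyl‑7‑oxabicyclo[4.1.0]heptan‑1‑yl]prop‑2‑enoate, via sodium phosphonate 6 (not isolated)
Conditions: 5, NaH, THF, 0 °C; then 4, 0 °C → rt
Reagents that add atoms: none
Why: Horner–Wadsworth–Emmons olefination of a non‑enolisable aldehyde with a stabilised phosphonate gives the E‑enoate and leaves both stereocentres untouched.

**Step 5**
Reactants: 7 epoxy enoate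
Product: 8 ethyl 3‑[(2S)‑2‑hydroxy‑2,6,6‑trimethylcyclohexylidene]propanoate (E/Z mixture at the exocyclic alkene)
Conditions: SmI2 (2.5 equiv), MeOH (3 equiv), THF, −78 °C
Reagents that add atoms: none
Why: Molander SmI2 reduction of a γ,δ‑epoxy enoate cleaves the allylic C–O bond and α‑protonation of the dienolate gives the δ‑hydroxy β,γ‑unsaturated ester; the carbinol C–O bond is never broken, so S is retained.

**Step 6**
Reactants: 8 alkylidene carbinol
Product: 9 ethyl 3‑[(1S,2S)‑2‑hydroxy‑2,6,6‑trimethylcyclohexyl]propanoate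
Conditions: H2 (1 atm), [Ir(cod)(PCy3)(py)]PF6 (5 mol%), CH2Cl2, rt
Reagents that add atoms: none
Why: Hydroxyl‑directed (Crabtree–Stork) hydrogenation delivers H2 to the alkene face bearing the tertiary OH, so the new ring C–H is cis to OH and the side chain trans (1S), from either alkene isomer.

**Step 7**
Reactants: 9 hydroxy ester
Product: 10 ethyl 3‑[(1S,2S)‑2,6,6‑trimethyl‑2‑(triethylsilyloxy)cyclohexyl]propanoate
Conditions: TESOTf, 2,6‑lutidine, CH2Cl2, −78 → 0 °C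
Reagents that add atoms: triethylsilyl trifluoromethanesulfonate, CC[Si](CC)(CC)OS(=O)(=O)C(F)(F)F
Why: Silyl triflate silylation protects the hindered tertiary alcohol against the bases, hydrides and phosphorylating agents that follow; no stereocentre is affected.

**Step 8**
Reactants: 10 ring ester; 11 tert‑butyl acetate
Product: 13 tert‑butyl 3‑oxo‑5‑[(1S,2S)‑2,6,6‑trimethyl‑2‑(triethylsilyloxy)cyclohexyl]pentanoate, via lithium enolate 12 (not isolated)
Conditions: 11 (3.5 equiv), LDA (3.5 equiv), THF, −78 °C; then 10, −78 → −20 °C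
Reagents that add atoms: none
Why: Crossed Claisen condensation: the non‑self‑condensing lithium enolate of tert‑butyl acetate is acylated by the unhindered ethyl ester and deprotonation of the β‑keto ester drives it to completion.

**Step 9**
Reactants: 13 β‑keto ester
Product: 15 tert‑butyl (2Z)‑3‑(diethoxyphosphoryloxy)‑5‑[(1S,2S)‑2,6,6‑trimethyl‑2‑(triethylsilyloxy)cyclohexyl]pent‑2‑enoate, via sodium enolate 14 (not isolated)
Conditions: NaH, Et2O, 0 °C; then ClP(O)(OEt)2, 0 °C → rt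
Reagents that add atoms: diethyl chlorophosphate, CCOP(=O)(Cl)OCC
Why: Weiler enol phosphate formation: the chelated sodium enolate is O‑phosphorylated with its Z geometry preserved.

**Step 10**
Reactants: 15 enol phosphate
Product: 16 tert‑butyl (2E)‑3‑methyl‑5‑[(1S,2S)‑2,6,6‑trimethyl‑2‑(triethylsilyloxy)cyclohexyl]pent‑2‑enoate
Conditions: Me2CuLi (from MeLi, CuI; 3 equiv), Et2O, −78 → −45 °C; aq NH4Cl/NH3
Reagents that add atoms: lithium dimethylcuprate, [Li+].C[Cu-]C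
Why: Cuprate addition–elimination on the enol phosphate (Sum–Weiler) replaces phosphate by methyl with retention, giving the E trisubstituted enoate.

**Step 11**
Reactants: 16 enoate
Product: 17 (2E)‑3‑methyl‑5‑[(1S,2S)‑2,6,6‑trimethyl‑2‑(triethylsilyloxy)cyclohexyl]pent‑2‑en‑1‑ol
Conditions: DIBAL‑H (2.5 equiv), CH2Cl2, −78 → 0 °C; Rochelle salt
Reagents that add atoms: none
Why: DIBAL‑H 1,2‑reduction of the unsaturated ester gives the allylic alcohol without touching the alkene geometry or the silyl ether.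

**Step 12**
Reactants: 17 allylic alcohol
Product: 18 (2E)‑1‑bromo‑3‑methyl‑5‑[(1S,2S)‑2,6,6‑trimethyl‑2‑(triethylsilyloxy)cyclohexyl]pent‑2‑ene
Conditions: CBr4, PPh3, CH2Cl2, 0 °C
Reagents that add atoms: carbon tetrabromide, BrC(Br)(Br)Br
Why: Appel bromination is neutral, proceeds by SN2 at the primary allylic carbon and keeps the E alkene and the TES ether.

**Step 13**
Reactants: 18 allylic bromide; 19 methyl acetoacetate
Product: 21 methyl (6E)‑7‑methyl‑3‑oxo‑9‑[(1S,2S)‑2,6,6‑trimethyl‑2‑(triethylsilyloxy)cyclohexyl]non‑6‑enoate, via acetoacetate dianion 20 (not isolated)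
Conditions: 19, NaH, THF, 0 °C; n‑BuLi, 0 °C; then 18, 0 °C → rt
Reagents that add atoms: none
Why: Weiler dianion alkylation: the terminal (γ) carbanion of the acetoacetate dianion displaces the allylic bromide by SN2 without allylic transposition.

**Step 14**
Reactants: 21 β‑keto ester
Product: 23 methyl (2Z,6E)‑3‑(diethoxyphosphoryloxy)‑7‑methyl‑9‑[(1S,2S)‑2,6,6‑trimethyl‑2‑(triethylsilyloxy)cyclohexyl]nona‑2,6‑dienoate, via sodium enolate 22 (not isolated)
Conditions: NaH, Et2O, 0 °C; then ClP(O)(OEt)2, 0 °C → rt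
Reagents that add atoms: diethyl chlorophosphate, CCOP(=O)(Cl)OCC
Why: Weiler Z‑enol phosphate formation from the chelated sodium enolate, as in step 9.

**Step 15**
Reactants: 23 enol phosphate
Product: 24 methyl (2E,6E)‑3,7‑dimethyl‑9‑[(1S,2S)‑2,6,6‑trimethyl‑2‑(triethylsilyloxy)cyclohexyl]nona‑2,6‑dienoate
Conditions: Me2CuLi (from MeLi, CuI; 3 equiv), Et2O, −78 → −45 °C; aq NH4Cl/NH3
Reagents that add atoms: lithium dimethylcuprate, [Li+].C[Cu-]C
Why: Stereoretentive cuprate addition–elimination on the enol phosphate sets the second E trisubstituted alkene.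

**Step 16**
Reactants: 24 dienoate
Product: 25 (2E,6E)‑3,7‑dimethyl‑9‑[(1S,2S)‑2,6,6‑trimethyl‑2‑(triethylsilyloxy)cyclohexyl]nona‑2,6‑dien‑1‑ol
Conditions: DIBAL‑H (2.5 equiv), CH2Cl2, −78 °C; Rochelle salt
Reagents that add atoms: none
Why: DIBAL‑H 1,2‑reduction of the enoate to the allylic alcohol.

**Step 17**
Reactants: 25 dienol
Product: 26 (2E,6E)‑1‑bromo‑3,7‑dimethyl‑9‑[(1S,2S)‑2,6,6‑trimethyl‑2‑(triethylsilyloxy)cyclohexyl]nona‑2,6‑diene
Conditions: CBr4, PPh3, CH2Cl2, 0 °C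
Reagents that add atoms: carbon tetrabromide, BrC(Br)(Br)Br
Why: Appel bromination under neutral conditions, as in step 12.

**Step 18**
Reactants: 26 allylic bromide; 19 methyl acetoacetate
Product: 28 methyl (6E,10E)‑7,11‑dimethyl‑3‑oxo‑13‑[(1S,2S)‑2,6,6‑trimethyl‑2‑(triethylsilyloxy)cyclohexyl]trideca‑6,10‑dienoate, via dilithium acetoacetate dianion 27 (not isolated)
Conditions: 19, LDA (2.1 equiv), THF, 0 °C; then 26, 0 °C → rt
Reagents that add atoms: none
Why: Weiler dianion γ‑alkylation, here through the dilithium dianion formed homogeneously with two equivalents of LDA (easy to dose on the smaller late‑stage scale); SN2 on the allylic bromide keeps the E alkene.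

**Step 19**
Reactants: 28 β‑keto ester
Product: 30 methyl (2Z,6E,10E)‑3‑(diethoxyphosphoryloxy)‑7,11‑dimethyl‑13‑[(1S,2S)‑2,6,6‑trimethyl‑2‑(triethylsilyloxy)cyclohexyl]trideca‑2,6,10‑trienoate, via sodium enolate 29 (not isolated)
Conditions: NaH, Et2O, 0 °C; then ClP(O)(OEt)2, 0 °C → rt
Reagents that add atoms: diethyl chlorophosphate, CCOP(=O)(Cl)OCC
Why: Weiler Z‑enol phosphate formation, as in step 9.

**Step 20**
Reactants: 30 enol phosphate
Product: 31 methyl (2E,6E,10E)‑3,7,11‑trimethyl‑13‑[(1S,2S)‑2,6,6‑trimethyl‑2‑(triethylsilyloxy)cyclohexyl]trideca‑2,6,10‑trienoate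
Conditions: Me2CuLi (from MeLi, CuI; 3 equiv), Et2O, −78 → −45 °C; aq NH4Cl/NH3
Reagents that add atoms: lithium dimethylcuprate, [Li+].C[Cu-]C
Why: Stereoretentive cuprate addition–elimination sets the third E trisubstituted alkene.

**Step 21**
Reactants: 31 trienoate
Product: 32 (2E,6E,10E)‑3,7,11‑trimethyl‑13‑[(1S,2S)‑2,6,6‑trimethyl‑2‑(triethylsilyloxy)cyclohexyl]trideca‑2,6,10‑trien‑1‑ol
Conditions: DIBAL‑H (2.5 equiv), CH2Cl2, −78 °C; Rochelle salt
Reagents that add atoms: none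
Why: DIBAL‑H 1,2‑reduction of the enoate gives the terminal allylic alcohol.

**Step 22**
Reactants: 32 TES ether
Product: 33 preluffariellolide A, (2E,6E,10E)‑13‑[(1S,2S)‑2‑hydroxy‑2,6,6‑trimethylcyclohexyl]‑3,7,11‑trimethyltrideca‑2,6,10‑trien‑1‑ol
Conditions: TBAF, THF, rt → 45 °C
Reagents that add atoms: none
Why: Fluoride desilylation of the tertiary TES ether is non‑acidic, so neither the tertiary carbinol nor the allylic alcohol and trisubstituted alkenes can ionise or isomerise.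

**Compound list**
1 | β‑cyclocitral | CC1=C(C=O)C(C)(C)CCC1 | starting material
2 | β‑cyclogeraniol | CC1=C(CO)C(C)(C)CCC1 | intermediate
3 | [(1S,6S)‑2,2,6‑trimethyl‑7‑oxabicyclo[4.1.0]heptan‑1‑yl]methanol | OC[C@]12O[C@@]1(C)CCCC2(C)C | intermediate
4 | (1R,6S)‑2,2,6‑trimethyl‑7‑oxabicyclo[4.1.0]heptane‑1‑carbaldehyde | O=C[C@]12O[C@@]1(C)CCCC2(C)C | intermediate
5 | triethyl phosphonoacetate | CCOC(=O)CP(=O)(OCC)OCC | starting material
6 | sodium salt of triethyl phosphonoacetate (sodium phosphonate) | [Na+].CCOC(=O)[CH-]P(=O)(OCC)OCC | intermediate (not isolated)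
7 | ethyl (2E)‑3‑[(1R,6S)‑2,2,6‑trimethyl‑7‑oxabicyclo[4.1.0]heptan‑1‑yl]prop‑2‑enoate | CCOC(=O)/C=C/[C@]12O[C@@]1(C)CCCC2(C)C | intermediate
8 | ethyl 3‑[(2S)‑2‑hydroxy‑2,6,6‑trimethylcyclohexylidene]propanoate (E/Z mixture) | CCOC(=O)CC=C1C(C)(C)CCC[C@]1(C)O | intermediate
9 | ethyl 3‑[(1S,2S)‑2‑hydroxy‑2,6,6‑trimethylcyclohexyl]propanoate | CCOC(=O)CC[C@H]1C(C)(C)CCC[C@]1(C)O | intermediate
10 | ethyl 3‑[(1S,2S)‑2,6,6‑trimethyl‑2‑(triethylsilyloxy)cyclohexyl]propanoate | CCOC(=O)CC[C@H]1C(C)(C)CCC[C@]1(C)O[Si](CC)(CC)CC | intermediate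
11 | tert‑butyl acetate | CC(=O)OC(C)(C)C | starting material
12 | lithium enolate of tert‑butyl acetate | [Li+].[O-]C(=C)OC(C)(C)C | intermediate (not isolated)
13 | tert‑butyl 3‑oxo‑5‑[(1S,2S)‑2,6,6‑trimethyl‑2‑(triethylsilyloxy)cyclohexyl]pentanoate | CC(C)(C)OC(=O)CC(=O)CC[C@H]1C(C)(C)CCC[C@]1(C)O[Si](CC)(CC)CC | intermediate
14 | sodium enolate of 13 | [Na+].CC(C)(C)OC(=O)/C=C(\[O-])CC[C@H]1C(C)(C)CCC[C@]1(C)O[Si](CC)(CC)CC | intermediate (not isolated)
15 | tert‑butyl (2Z)‑3‑(diethoxyphosphoryloxy)‑5‑[(1S,2S)‑2,6,6‑trimethyl‑2‑(triethylsilyloxy)cyclohexyl]pent‑2‑enoate | CC(C)(C)OC(=O)/C=C(\OP(=O)(OCC)OCC)CC[C@H]1C(C)(C)CCC[C@]1(C)O[Si](CC)(CC)CC | intermediate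
16 | tert‑butyl (2E)‑3‑methyl‑5‑[(1S,2S)‑2,6,6‑trimethyl‑2‑(triethylsilyloxy)cyclohexyl]pent‑2‑enoate | CC(C)(C)OC(=O)/C=C(\C)CC[C@H]1C(C)(C)CCC[C@]1(C)O[Si](CC)(CC)CC | intermediate
17 | (2E)‑3‑methyl‑5‑[(1S,2S)‑2,6,6‑trimethyl‑2‑(triethylsilyloxy)cyclohexyl]pent‑2‑en‑1‑ol | OC/C=C(\C)CC[C@H]1C(C)(C)CCC[C@]1(C)O[Si](CC)(CC)CC | intermediate
18 | (2E)‑1‑bromo‑3‑methyl‑5‑[(1S,2S)‑2,6,6‑trimethyl‑2‑(triethylsilyloxy)cyclohexyl]pent‑2‑ene | BrC/C=C(\C)CC[C@H]1C(C)(C)CCC[C@]1(C)O[Si](CC)(CC)CC | intermediate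
19 | methyl acetoacetate | COC(=O)CC(C)=O | starting material
20 | sodium lithium dianion of methyl acetoacetate | [Li+].[Na+].C=C([O-])C=C([O-])OC | intermediate (not isolated)
21 | methyl (6E)‑7‑methyl‑3‑oxo‑9‑[(1S,2S)‑2,6,6‑trimethyl‑2‑(triethylsilyloxy)cyclohexyl]non‑6‑enoate | COC(=O)CC(=O)CC/C=C(\C)CC[C@H]1C(C)(C)CCC[C@]1(C)O[Si](CC)(CC)CC | intermediate
22 | sodium enolate of 21 | [Na+].COC(=O)/C=C(\[O-])CC/C=C(\C)CC[C@H]1C(C)(C)CCC[C@]1(C)O[Si](CC)(CC)CC | intermediate (not isolated)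
23 | methyl (2Z,6E)‑3‑(diethoxyphosphoryloxy)‑7‑methyl‑9‑[(1S,2S)‑2,6,6‑trimethyl‑2‑(triethylsilyloxy)cyclohexyl]nona‑2,6‑dienoate | COC(=O)/C=C(\OP(=O)(OCC)OCC)CC/C=C(\C)CC[C@H]1C(C)(C)CCC[C@]1(C)O[Si](CC)(CC)CC | intermediate
24 | methyl (2E,6E)‑3,7‑dimethyl‑9‑[(1S,2S)‑2,6,6‑trimethyl‑2‑(triethylsilyloxy)cyclohexyl]nona‑2,6‑dienoate | COC(=O)/C=C(\C)CC/C=C(\C)CC[C@H]1C(C)(C)CCC[C@]1(C)O[Si](CC)(CC)CC | intermediate
25 | (2E,6E)‑3,7‑dimethyl‑9‑[(1S,2S)‑2,6,6‑trimethyl‑2‑(triethylsilyloxy)cyclohexyl]nona‑2,6‑dien‑1‑ol | OC/C=C(\C)CC/C=C(\C)CC[C@H]1C(C)(C)CCC[C@]1(C)O[Si](CC)(CC)CC | intermediate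
26 | (2E,6E)‑1‑bromo‑3,7‑dimethyl‑9‑[(1S,2S)‑2,6,6‑trimethyl‑2‑(triethylsilyloxy)cyclohexyl]nona‑2,6‑diene | BrC/C=C(\C)CC/C=C(\C)CC[C@H]1C(C)(C)CCC[C@]1(C)O[Si](CC)(CC)CC | intermediate
27 | dilithium dianion of methyl acetoacetate | [Li+].[Li+].C=C([O-])C=C([O-])OC | intermediate (not isolated)
28 | methyl (6E,10E)‑7,11‑dimethyl‑3‑oxo‑13‑[(1S,2S)‑2,6,6‑trimethyl‑2‑(triethylsilyloxy)cyclohexyl]trideca‑6,10‑dienoate | COC(=O)CC(=O)CC/C=C(\C)CC/C=C(\C)CC[C@H]1C(C)(C)CCC[C@]1(C)O[Si](CC)(CC)CC | intermediate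
29 | sodium enolate of 28 | [Na+].COC(=O)/C=C(\[O-])CC/C=C(\C)CC/C=C(\C)CC[C@H]1C(C)(C)CCC[C@]1(C)O[Si](CC)(CC)CC | intermediate (not isolated)
30 | methyl (2Z,6E,10E)‑3‑(diethoxyphosphoryloxy)‑7,11‑dimethyl‑13‑[(1S,2S)‑2,6,6‑trimethyl‑2‑(triethylsilyloxy)cyclohexyl]trideca‑2,6,10‑trienoate | COC(=O)/C=C(\OP(=O)(OCC)OCC)CC/C=C(\C)CC/C=C(\C)CC[C@H]1C(C)(C)CCC[C@]1(C)O[Si](CC)(CC)CC | intermediate
31 | methyl (2E,6E,10E)‑3,7,11‑trimethyl‑13‑[(1S,2S)‑2,6,6‑trimethyl‑2‑(triethylsilyloxy)cyclohexyl]trideca‑2,6,10‑trienoate | COC(=O)/C=C(\C)CC/C=C(\C)CC/C=C(\C)CC[C@H]1C(C)(C)CCC[C@]1(C)O[Si](CC)(CC)CC | intermediate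
32 | (2E,6E,10E)‑3,7,11‑trimethyl‑13‑[(1S,2S)‑2,6,6‑trimethyl‑2‑(triethylsilyloxy)cyclohexyl]trideca‑2,6,10‑trien‑1‑ol | OC/C=C(\C)CC/C=C(\C)CC/C=C(\C)CC[C@H]1C(C)(C)CCC[C@]1(C)O[Si](CC)(CC)CC | intermediate
33 | preluffariellolide A | OC/C=C(\C)CC/C=C(\C)CC/C=C(\C)CC[C@H]1C(C)(C)CCC[C@]1(C)O | target

**Totals**
Total steps: 22. Longest linear sequence: 22 steps (1 → 33).

**Three steps most likely to fail, with fallbacks**

Step 2 (the hindered tetrasubstituted allylic alcohol may epoxidise slowly or with reduced ee). The fallback sets out from 2 and comes back at 3. Epoxidise 2 with mCPBA (NaHCO3, CH2Cl2, 0 °C) to the racemic epoxy alcohol F1. Acylate with (1S)‑(−)‑camphanic chloride (Et3N, DMAP, CH2Cl2) and separate the two diastereomeric esters by crystallisation or chromatography to obtain the (1S,6S)‑epoxy camphanate F2. Methanolysis (K2CO3, MeOH, 0 °C) returns enantiopure 3.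

Step 5 (the samarium alkoxide of the Z isomer can lactonise, and over‑reduction is possible). The fallback sets out from 4 and comes back at 8. Aldol addition of the lithium enolate of ethyl acetate (LDA, EtOAc, THF, −78 °C) to 4 gives the β‑hydroxy ester F3 as a carbinol epimer mixture, which is inconsequential. 1,1'‑Thiocarbonyldiimidazole (DMAP, ClCH2CH2Cl, 60 °C) converts it into the imidazolylthiocarbonate F4. Bu3SnH/AIBN (toluene, 80 °C) generates the carbinyl radical, which opens the adjacent oxirane (Barton epoxy‑alcohol fragmentation); the tertiary alkoxyl radical is reduced to 8.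

Step 6 (Ir may isomerise the β,γ‑alkene into conjugation or ionise the tertiary allylic alcohol before the directed delivery). The fallback sets out from 4 and comes back at 9, bypassing steps 4–6. Ando Z‑selective olefination of 4 with ethyl (diphenoxyphosphoryl)acetate (NaH, THF, −78 °C) gives the (Z)‑epoxy enoate F5. Tsuji–Shimizu hydrogenolysis (Pd2(dba)3·CHCl3, n‑Bu3P, HCO2H/Et3N, dioxane, rt) should proceed with net retention for the Z isomer: the π‑allyl forms with inversion, isomerises so that Pd moves to the oxygen face, and hydride is delivered internally. This gives the unsaturated hydroxy ester F6 with the ring C–H cis to OH. H2, Pd/C (EtOAc) then saturates the side‑chain alkene to give 9.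

**Further compounds**
F1 | step 2 | racemic (2,2,6‑trimethyl‑7‑oxabicyclo[4.1.0]heptan‑1‑yl)methanol | OCC12OC1(C)CCCC2(C)C
F2 | step 2 | [(1S,6S)‑2,2,6‑trimethyl‑7‑oxabicyclo[4.1.0]heptan‑1‑yl]methyl (1S,4R)‑camphanate | O=C(OC[C@]12O[C@@]1(C)CCCC2(C)C)[C@@]34CC[C@@](C)(C(=O)O3)C4(C)C
F3 | step 5 | ethyl 3‑hydroxy‑3‑[(1S,6S)‑2,2,6‑trimethyl‑7‑oxabicyclo[4.1.0]heptan‑1‑yl]propanoate (epimer mixture at C3) | CCOC(=O)CC(O)[C@]12O[C@@]1(C)CCCC2(C)C
F4 | step 5 | ethyl 3‑(imidazol‑1‑ylcarbothioyloxy)‑3‑[(1S,6S)‑2,2,6‑trimethyl‑7‑oxabicyclo[4.1.0]heptan‑1‑yl]propanoate | CCOC(=O)CC(OC(=S)n1ccnc1)[C@]12O[C@@]1(C)CCCC2(C)C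
F5 | step 6 | ethyl (2Z)‑3‑[(1R,6S)‑2,2,6‑trimethyl‑7‑oxabicyclo[4.1.0]heptan‑1‑yl]prop‑2‑enoate | CCOC(=O)/C=C\[C@]12O[C@@]1(C)CCCC2(C)C
F6 | step 6 | ethyl (2E)‑3‑[(1S,2S)‑2‑hydroxy‑2,6,6‑trimethylcyclohexyl]prop‑2‑enoate | CCOC(=O)/C=C/[C@H]1C(C)(C)CCC[C@]1(C)O
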